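The depside is cut at its aryl ester into a ring B acid and a ring A phenol. Ring B (C1 carbonyl, C2 heptyl, C4/C6 methoxy) carries heptyl and carboxyl on adjacent carbons with the C6 methoxy next to the carboxyl carbon, the pattern a 3-methoxyaryne returns on carbometalation. One flask therefore converts 1-bromo-2-iodo-3,5-dimethoxybenzene, heptylmagnesium bromide and carbon dioxide into 2-heptyl-4,6-dimethoxybenzoic acid, forming both the C2–heptyl and C1–carboxyl bonds. Ring A is built separately from methyl orsellinate (4-O protection, 2-O-methylation, lateral hexylation, ester exchange), joined through a mixed anhydride and unmasked by hydrogenolysis.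

Key step: step 3

Remark: the target has no stereocentre; ring A needs its ortho oxygen as a methyl ether and its para oxygen free for acylation, so the para hydroxyl of methyl orsellinate is masked before the ortho hydroxyl is methylated.

Step 1
Reactants: 1 1-bromo-3,5-dimethoxybenzene
Product: 2 1-bromo-2-iodo-3,5-dimethoxybenzene
Conditions: N-iodosuccinimide (1.05 equiv), MeCN, rt, dark
Reagents that add atoms: N-iodosuccinimide, O=C1CCC(=O)N1I
Why: Electrophilic aromatic iodination should go to C2 (equivalent to C6), which is para to one methoxy and ortho to the other, in preference to the more crowded carbon lying ortho to both methoxy groups.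

Step 2
Reactants: 3 1-bromoheptane
Product: 4 heptylmagnesium bromide
Conditions: Mg turnings, I2 (crystal), THF, 40 °C to reflux; titrate
Reagents that add atoms: magnesium, [Mg]
Why: Direct magnesium insertion into a primary alkyl bromide (Grignard reagent formation) is routine, and titration allows the stoichiometry of step 3 to be set exactly.

Step 3
Reactants: 2 1-bromo-2-iodo-3,5-dimethoxybenzene; 4 heptylmagnesium bromide; 5 carbon dioxide
Product: 9 2-heptyl-4,6-dimethoxybenzoic acid, via 2-bromo-4,6-dimethoxyphenylmagnesium chloride 6 (not isolated), via 3,5-dimethoxybenzyne 7 (not isolated), via 2-heptyl-4,6-dimethoxyphenylmagnesium bromide 8 (not isolated)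
Conditions: iPrMgCl·LiCl (1.0 equiv), THF, −40 °C, 30 min; then 4 (3 equiv), −40 → 50 °C; then CO2 (gas), 0 °C; 1 M HCl work-up
Reagents that add atoms: none
Why: Iodine–magnesium exchange at C2 (iodide exchanges far faster than bromide) gives the ortho-bromoaryl Grignard 6, which on warming loses MgBrCl to give aryne 7; heptylmagnesium bromide adds across the strained triple bond to give aryl Grignard 8, and carbon dioxide converts the new C–Mg bond into the carboxylate. The closest known reaction type is the carbomagnesiation of 3-alkoxyarynes generated from 1,2-dihaloarenes, followed by electrophilic trapping of the resulting arylmagnesium. No ring is closed and no stereocentre is formed; the two skeletal bonds made are C2–heptyl and C1–carboxyl of ring B. The step needs regioselective addition: the methoxy group flanking the aryne polarises the triple bond inductively and coordinates magnesium, so carbon should bond to the distal aryne carbon and magnesium should sit on the carbon next to methoxy, which is the one carboxylated. It also needs a single carbon nucleophile in the flask, which is secured by using exactly one equivalent of the exchange reagent and letting it be consumed at −40 °C before 4 is added and the mixture is warmed.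

Step 4
Reactants: 10 methyl orsellinate (methyl 2,4-dihydroxy-6-methylbenzoate)
Product: 11 methyl 2-hydroxy-4-(methoxymethoxy)-6-methylbenzoate
Conditions: MOMCl (1.1 equiv), iPr2NEt (1.5 equiv), CH2Cl2, 0 °C → rt
Reagents that add atoms: chloromethyl methyl ether, COCCl
Why: O-alkylation (acetal protection) should occur only at the free 4-OH, because the 2-OH is hydrogen-bonded to the ester carbonyl and is not alkylated under amine-base conditions.

Step 5
Reactants: 11 methyl 2-hydroxy-4-(methoxymethoxy)-6-methylbenzoate
Product: 12 methyl 2-methoxy-4-(methoxymethoxy)-6-methylbenzoate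
Conditions: MeI (3 equiv), K2CO3 (3 equiv), DMF, 50 °C
Reagents that add atoms: iodomethane, CI
Why: Williamson etherification with carbonate in a dipolar aprotic solvent methylates the chelated phenol, while the acetal and the ester are inert to these conditions.

Step 6
Reactants: 12 methyl 2-methoxy-4-(methoxymethoxy)-6-methylbenzoate; 13 1-iodohexane
Product: 15 methyl 2-heptyl-6-methoxy-4-(methoxymethoxy)benzoate, via methyl 2-(lithiomethyl)-6-methoxy-4-(methoxymethoxy)benzoate 14 (not isolated)
Conditions: LiN(iPr)2 (1.2 equiv), THF, −78 °C; then 13 (1.5 equiv), DMPU, −78 → 0 °C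
Reagents that add atoms: none
Why: Lateral lithiation of the ortho-toluate gives an ester-stabilised benzylic anion that should be alkylated by the primary iodide in an SN2 reaction, extending the methyl group to heptyl.

Step 7
Reactants: 15 methyl 2-heptyl-6-methoxy-4-(methoxymethoxy)benzoate
Product: 17 2-heptyl-4-hydroxy-6-methoxybenzoic acid, via 2-heptyl-6-methoxy-4-(methoxymethoxy)benzoic acid 16 (not isolated)
Conditions: KOH (10 equiv), DMSO/H2O 4:1, 90 °C; then 3 M aq. HCl, THF, rt
Reagents that add atoms: potassium hydroxide, [K+].[OH-]
Why: Forcing saponification cleaves the doubly ortho-substituted ester while the base-stable acetal survives, and the subsequent acid treatment hydrolyses the methoxymethyl acetal to release the 4-OH.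

Step 8
Reactants: 17 2-heptyl-4-hydroxy-6-methoxybenzoic acid
Product: 18 benzyl 2-heptyl-4-hydroxy-6-methoxybenzoate
Conditions: BnBr (1.05 equiv), KHCO3 (1.2 equiv), DMF, rt
Reagents that add atoms: benzyl bromide, BrCc1ccccc1
Why: Hydrogencarbonate deprotonates only the carboxylic acid, so SN2 O-alkylation of the carboxylate should give the benzyl ester and leave the less acidic phenol free.

Step 9
Reactants: 9 2-heptyl-4,6-dimethoxybenzoic acid; 18 benzyl 2-heptyl-4-hydroxy-6-methoxybenzoate
Product: 20 benzyl 2-heptyl-4-[(2-heptyl-4,6-dimethoxybenzoyl)oxy]-6-methoxybenzoate, via 2-heptyl-4,6-dimethoxybenzoic trifluoroacetic anhydride 19 (not isolated)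
Conditions: (CF3CO)2O (4 equiv), toluene, rt
Reagents that add atoms: none
Why: Mixed-anhydride esterification suits a hindered, electron-rich benzoic acid, whose trifluoroacetyl mixed anhydride ionises readily towards the acylium ion and should acylate the unhindered 4-OH of 18 without touching the benzyl ester.

Step 10
Reactants: 20 benzyl 2-heptyl-4-[(2-heptyl-4,6-dimethoxybenzoyl)oxy]-6-methoxybenzoate
Product: 21 2-heptyl-4-[(2-heptyl-4,6-dimethoxybenzoyl)oxy]-6-methoxybenzoic acid (target)
Conditions: H2 (1 atm), 10% Pd/C, EtOAc, rt
Reagents that add atoms: none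
Why: Catalytic hydrogenolysis cleaves the benzylic C–O bond of the benzyl ester under neutral conditions that should leave the aryl ester and the methyl ethers intact.

Compound list
1 | 1-bromo-3,5-dimethoxybenzene | COc1cc(Br)cc(OC)c1 | starting material
2 | 1-bromo-2-iodo-3,5-dimethoxybenzene | COc1cc(OC)c(I)c(Br)c1 | intermediate
3 | 1-bromoheptane | CCCCCCCBr | starting material
4 | heptylmagnesium bromide | CCCCCCC[Mg]Br | intermediate
5 | carbon dioxide | O=C=O | starting material
6 | 2-bromo-4,6-dimethoxyphenylmagnesium chloride | COc1cc(OC)c([Mg]Cl)c(Br)c1 | intermediate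
7 | 3,5-dimethoxybenzyne | COC1=CC(OC)=CC#C1 | intermediate
8 | 2-heptyl-4,6-dimethoxyphenylmagnesium bromide | CCCCCCCc1cc(OC)cc(OC)c1[Mg]Br | intermediate
9 | 2-heptyl-4,6-dimethoxybenzoic acid | CCCCCCCc1cc(OC)cc(OC)c1C(=O)O | intermediate
10 | methyl orsellinate (methyl 2,4-dihydroxy-6-methylbenzoate) | COC(=O)c1c(C)cc(O)cc1O | starting material
11 | methyl 2-hydroxy-4-(methoxymethoxy)-6-methylbenzoate | COC(=O)c1c(C)cc(OCOC)cc1O | intermediate
12 | methyl 2-methoxy-4-(methoxymethoxy)-6-methylbenzoate | COC(=O)c1c(C)cc(OCOC)cc1OC | intermediate
13 | 1-iodohexane | CCCCCCI | starting material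
14 | methyl 2-(lithiomethyl)-6-methoxy-4-(methoxymethoxy)benzoate | COC(=O)c1c(C[Li])cc(OCOC)cc1OC | intermediate
15 | methyl 2-heptyl-6-methoxy-4-(methoxymethoxy)benzoate | CCCCCCCc1cc(OCOC)cc(OC)c1C(=O)OC | intermediate
16 | 2-heptyl-6-methoxy-4-(methoxymethoxy)benzoic acid | CCCCCCCc1cc(OCOC)cc(OC)c1C(=O)O | intermediate
17 | 2-heptyl-4-hydroxy-6-methoxybenzoic acid | CCCCCCCc1cc(O)cc(OC)c1C(=O)O | intermediate
18 | benzyl 2-heptyl-4-hydroxy-6-methoxybenzoate | CCCCCCCc1cc(O)cc(OC)c1C(=O)OCc1ccccc1 | intermediate
19 | 2-heptyl-4,6-dimethoxybenzoic trifluoroacetic anhydride | CCCCCCCc1cc(OC)cc(OC)c1C(=O)OC(=O)C(F)(F)F | intermediate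
20 | benzyl 2-heptyl-4-[(2-heptyl-4,6-dimethoxybenzoyl)oxy]-6-methoxybenzoate | CCCCCCCc1cc(OC(=O)c2c(CCCCCCC)cc(OC)cc2OC)cc(OC)c1C(=O)OCc1ccccc1 | intermediate
21 | 2-heptyl-4-[(2-heptyl-4,6-dimethoxybenzoyl)oxy]-6-methoxybenzoic acid | CCCCCCCc1cc(OC(=O)c2c(CCCCCCC)cc(OC)cc2OC)cc(OC)c1C(=O)O | target

Total step count: 10.
Longest linear sequence: 7 steps (steps 4, 5, 6, 7, 8, 9, 10).

The three steps most likely to fail are step 3, step 6 and step 7, in that order.

First, step 3. The aryne may be intercepted by the aryl Grignards 6 or 8 instead of by 4, leading to biaryl formation. The ortho-bromo Grignard may also eliminate sluggishly, so that carboxylation traps it before addition has occurred. Carboxylation of the surplus alkyl Grignard additionally gives a second acid that has to be separated. The fallback for step 3 sets out from 1 and 4 and comes back to the route at 9 without any aryne: Kumada coupling (NiCl2(dppp), THF, reflux) should give 1-heptyl-3,5-dimethoxybenzene F1, Vilsmeier–Haack formylation of F1 (POCl3, DMF, 0 → 60 °C), expected at the carbon ortho to the alkyl chain and para to a methoxy group, should give 2-heptyl-4,6-dimethoxybenzaldehyde F2, and Pinnick oxidation of F2 (NaClO2, NaH2PO4, 2-methyl-2-butene, t-BuOH/H2O) should deliver acid 9.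

Second, step 6. The benzylic anion may attack the ester of unreacted 12 (self-condensation), or proton exchange between product and anion may cause over-alkylation. The fallback for step 6 sets out from 12 and comes back to the route at 16, moving the alkylation to the carboxylate stage where no electrophilic ester is present: saponification of 12 (KOH, DMSO/H2O, 90 °C; cold acidification to pH 4) should give 2-methoxy-4-(methoxymethoxy)-6-methylbenzoic acid F3, double deprotonation of F3 with LiN(iPr)2 (2.2 equiv, THF, −78 → 0 °C) should give the dianion lithium 2-(lithiomethyl)-6-methoxy-4-(methoxymethoxy)benzoate F4, and alkylation of F4 with 13 followed by cold dilute HCl to pH 4 should give 16, which the acid stage of step 7 then converts into 17.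

Third, step 7. The electron-rich hydroxy acid may lose carbon dioxide during the acidic removal of the acetal. The fallback for step 7 sets out from 15 and comes back to the route at 18, moving the acid treatment to a stage where no free carboxylic acid is present: after the saponification, 16 is isolated by cold acidification to pH 4 only, benzylation of 16 (BnBr, K2CO3, DMF, rt) should give benzyl 2-heptyl-6-methoxy-4-(methoxymethoxy)benzoate F5, and acetal cleavage of F5 (3 M aq. HCl, THF, rt) should give 18 directly, so that the selective carboxylate benzylation of step 8 is not needed.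

Further compounds
F1 | step 3 | 1-heptyl-3,5-dimethoxybenzene | CCCCCCCc1cc(OC)cc(OC)c1
F2 | step 3 | 2-heptyl-4,6-dimethoxybenzaldehyde | CCCCCCCc1cc(OC)cc(OC)c1C=O
F3 | step 6 | 2-methoxy-4-(methoxymethoxy)-6-methylbenzoic acid | Cc1cc(OCOC)cc(OC)c1C(=O)O
F4 | step 6 | lithium 2-(lithiomethyl)-6-methoxy-4-(methoxymethoxy)benzoate | [Li]Cc1cc(OCOC)cc(OC)c1C(=O)O[Li]
F5 | step 7 | benzyl 2-heptyl-6-methoxy-4-(methoxymethoxy)benzoate | CCCCCCCc1cc(OCOC)cc(OC)c1C(=O)OCc1ccccc1
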